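In the autumn run, the ratio r of isomer of the product to target stays level from 4.00 h on while both readings climb. In the winter run it stays level from 2.50 h. Read this as equilibrium between the two: thermodynamic rather than kinetic control.

all flasks: starting material 0.050 M
- autumn: partner 0.024 M (fed, over 1.5 h); protic impurity 0.025 M; temperature 18 °C; run made earlier; the fed solution adds 0.50 times the starting volume
- winter: partner 0.044 M (fed, over 1.5 h); protic impurity 0.025 M; temperature 34 °C; run made earlier; the fed solution adds 0.50 times the starting volume
- Tuesday's: partner 0.0400 M (fed, over 1.5 h); protic impurity 0.0250 M; at 10 °C throughout; the fed solution adds 0.50 times the starting volume; time 15 h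
- Saturday's: partner 0.0550 M (fed, over 1.5 h); protic impurity 0.0250 M; at 10 °C until 1.5 h, from then on at 40 °C; the fed solution adds 0.50 times the starting volume; time 15 h

| run | time / h | target / % | isomer of the product / % |
|---|---|---|---|
| autumn | 0.833 | 0.9 | 0 |
| autumn | 2.50 | 8.3 | 2.8 |
| autumn | 4.00 | 10.6 | 4.9 |
| autumn | 6.00 | 14.4 | 5.9 |
| autumn | 10.0 | 20.2 | 8.8 |
| autumn | 12.0 | 23.3 | 13.5 |
| autumn | 15.0 | 28.4 | 11.7 |
| winter | 0.667 | 9.2 | 2.2 |
| winter | 1.33 | 22.6 | 3.6 |
| winter | 2.00 | 27.2 | 4.1 |
| winter | 2.50 | 34.7 | 5.9 |
| winter | 3.00 | 38.8 | 5.7 |
| winter | 4.00 | 43.6 | 5.0 |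
| winter | 5.00 | 45.6 | 5.9 |

(standard deviation of a reading: 1 percentage point)

- every charge counts on the volume at the start, and the solution that is fed holds the whole dose

- which of the two ends with the higher share of target in all that became target or isomer of the product ("neither" if they lie within 2 percentage points) (Tuesday's / Saturday's / neither)
- share of target in all that became target or isomer of the product, Tuesday's
- share of target in all that became target or isomer of the product, Saturday's

1. Pool the level readings. Autumn gives r = 0.462. Winter gives r = 0.138.

2. Draw ln r against inverse absolute temperature. The slope is B = 6750 K.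

3. Define the resting share S = 1/(1 + r), the share of target at equilibrium between the pair. Extrapolate to 10 °C: S = 52.9%. Extrapolate to 40 °C: the resting share S = 91.7%.

4. Bound Tuesday's from below by S at 10 °C. Take isomer as formed from target: it can then lag but not lead.

5. Compute the lag as a correction. Let product form steadily and isomer trail by a time τ. The share at time t then exceeds S by (1 − S)τ/t. Autumn's reading at 2.50 h gives τ = 0.505 h. Allow a generous slowing by 4 on cooling to 10 °C. Tuesday's upper bound is 59.3%.

6. Bound Saturday's from below by winter's resting share, 87.9%, since r read at the warmer temperature is lower than r read at the cooler one. For the upper bound, add to S at 40 °C the correction with autumn's τ, counted from the change of temperature: 92.0%.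

7. The forecast says 59% for Tuesday's, near the top of its bracket, and 87% for Saturday's, just below the lower bound, on the ground: “Target therefore has the higher activation energy”.

8. The flasks give 57.0% for Tuesday's and 91.2% for Saturday's, both inside the brackets, so Saturday's ends higher.

    starting material ⇌ intermediate + leaving ligand (K = 0.00340 M, k = 2.97 × 10⁻⁴ min⁻¹, Ea = 94.0 kJ mol⁻¹, ΔH = −58.0 kJ mol⁻¹)
    partner + intermediate → target (k = 1.46 M⁻¹ min⁻¹, Ea = 67.0 kJ mol⁻¹)
    target ⇌ isomer of the product (K = 0.910, k = 0.00476 min⁻¹, Ea = 100 kJ mol⁻¹, ΔH = −55.0 kJ mol⁻¹)
    starting material + protic impurity → quenched substrate (k = 0.00774 M⁻¹ min⁻¹, Ea = 80.0 kJ mol⁻¹)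
    intermediate → decomposed reagent (k = 5.48 × 10⁻⁵ min⁻¹, Ea = 103 kJ mol⁻¹)
    (constants at 10 °C)

Tuesday's share stands at 57.0% because isomer of the product runs back to target: without that backward run it falls to 21.3%. Left until 150 h, Tuesday's sinks to 52.4%, so its share at 15 h still holds a lag. Carry S at 40 °C, 91.7%, to the neighbour of Saturday's charged with 0.20 M of starting material. That flask keeps 58.0% of its starting material unconverted and still ends at 91.2%.

(The readings are calculated from invented constants, and the scatter is random.)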